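**Plan**

- Target numbering: lactone O1, C2(=O), C3, C3a(H), ether O4, C5(CH3, chain), C6, C6a(CH3). On the ether ring (O4, C5, C6, C6a, C3a) the C5 methyl group and the C3a–C3 bond point to the same face, so both can descend from one three-carbon bridge laid across the two α-carbons of a furan whose oxygen becomes O4.
- Retrosynthesis: O1–C6a is cut first (lactonisation onto a C6=C6a alkene) and the C5 methyl is traced back to a CH2CO2H arm. The two acetic acid arms are rejoined through one ketone carbon to an 8-oxabicyclo[3.2.1]octadiene. In that bicycle C3a–C3 and C5–CH2 are cut to give 4-methyl-2-(12-phenyldodecyl)furan and a 2-siloxyvinyl diazoacetate. Last come the furan–chain and chain–phenyl bonds.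
- Forward: the chain is built and joined to 3-methylfuran; the (4+3) annulation closes the oxygen-bridged seven-membered ring; chlorination and retro-Claisen cleavage open it to a cis-2,5-dihydrofuran diacetate; iodolactonisation closes the lactone ring; one tin hydride operation removes iodine and the surplus carboxyl carbon.
- Stereochemistry: C3a and C5 arise together in the annulation (cis through the bridge, absolute sense from Rh2(PTAD)4). C6a is set when the carboxylate tethered at C3a closes on its own face of the alkene.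

Key step: step 5

Assumption: the route is written for the Rh2(PTAD)4 enantiomer that delivers the (1R,5R) annulation product; the first run shows which one that is.

**Route**

Step 1
Reactants: 1 phenylmagnesium bromide; 2 1,12-dibromododecane
Product: 3 (12-bromododecyl)benzene
Conditions: 1 (1.0 equiv) added to 2 (3 equiv), Li2CuCl4 (2 mol%), THF, −10 °C → rt
Reagents that add atoms: none
Why: Copper-catalysed Kochi-type cross-coupling of an aryl Grignard reagent with a primary alkyl bromide; the excess of 2 should suppress double arylation and is recovered.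

Step 2
Reactants: 4 3-methylfuran; 3 (12-bromododecyl)benzene
Product: 6 4-methyl-2-(12-phenyldodecyl)furan, via furyllithium 5 (not isolated)
Conditions: 4 (1.5 equiv), n-BuLi, TMEDA, THF, −78 → 0 °C; then 3, 0 °C → rt
Reagents that add atoms: none
Why: α-Metalation of the furan is expected to favour C5, the α-position remote from the methyl group, and the furyllithium is alkylated by the primary bromide in an SN2 reaction.

Step 3
Reactants: 7 methyl acetoacetate
Product: 8 methyl 2-diazo-3-oxobutanoate
Conditions: p-ABSA, Et3N, MeCN, 0 °C → rt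
Reagents that add atoms: 4-acetamidobenzenesulfonyl azide (p-ABSA), CC(=O)Nc1ccc(cc1)S(=O)(=O)N=[N+]=[N-]
Why: Regitz diazo transfer from the sulfonyl azide to the doubly activated methylene group.

Step 4
Reactants: 8 methyl 2-diazo-3-oxobutanoate
Product: 9 methyl 3-[(tert-butyldimethylsilyl)oxy]-2-diazobut-3-enoate
Conditions: TBSOTf, Et3N, CH2Cl2, 0 °C
Reagents that add atoms: tert-butyldimethylsilyl trifluoromethanesulfonate (TBSOTf), CC(C)(C)[Si](C)(C)OS(=O)(=O)C(F)(F)F
Why: Soft enolisation of the methyl ketone and O-silylation give the 2-siloxyvinyl diazoacetate, the standard precursor of a donor/acceptor vinylcarbene.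

Step 5
Reactants: 6 4-methyl-2-(12-phenyldodecyl)furan; 9 methyl 3-[(tert-butyldimethylsilyl)oxy]-2-diazobut-3-enoate
Product: 11 methyl (1R,5R)-3-[(tert-butyldimethylsilyl)oxy]-7-methyl-5-(12-phenyldodecyl)-8-oxabicyclo[3.2.1]octa-2,6-diene-2-carboxylate, via divinylcyclopropane 10 (not isolated)
Conditions: 9 (2 equiv) added over 3 h to 6 and Rh2(PTAD)4 (1 mol%; enantiomer chosen for (1R,5R)-11), hexanes, −26 °C → rt
Reagents that add atoms: none
Why: Loss of dinitrogen from 9 on the dirhodium tetracarboxylate gives an electrophilic siloxyvinylcarbene complex, which attacks the unsubstituted α-carbon of 6 (furan C5) and closes onto the methyl-bearing C4 to give cis-divinylcyclopropane 10 with the siloxyvinyl group endo; a boat-like Cope [3,3] shift then joins the vinyl CH2 to the chain-bearing furan C2 and breaks the cyclopropane bond to C4. The closest known reaction is the dirhodium-catalysed tandem cyclopropanation–Cope rearrangement, a formal (4+3) annulation, of 2-siloxyvinyl diazoacetates with furans, which tolerates 2,5-dialkylfurans and so the formation of a quaternary bridgehead. The three-membered ring closes by concerted carbene addition to the C4=C5 bond, and the seven-membered carbocycle, bridged by the furan oxygen, closes in the sigmatropic ring expansion of that cyclopropane. The two new stereocentres, C1 and C5 of 11, are locked cis to each other because the three-carbon unit can only span one face of the furan, and the chiral carboxylate ligands decide which face that is. The step needs attack at the free α-position and closure of the cyclopropane in preference to dipolar opening of the furan: the free α-carbon is the less hindered one and the charge developing at C4 is stabilised by the methyl group, while the donor siloxy group and the hydrocarbon solvent favour the concerted path. Carbene that nevertheless enters at the substituted α-carbon on the same face gives an isomeric adduct that converges on diester 15 after step 8.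

Step 6
Reactants: 11 methyl (1R,5R)-3-[(tert-butyldimethylsilyl)oxy]-7-methyl-5-(12-phenyldodecyl)-8-oxabicyclo[3.2.1]octa-2,6-diene-2-carboxylate
Product: 13 methyl (1R,5R)-2-chloro-7-methyl-3-oxo-5-(12-phenyldodecyl)-8-oxabicyclo[3.2.1]oct-6-ene-2-carboxylate, via ammonium enolate 12 (not isolated)
Conditions: TBAF (1.05 equiv), THF, −78 °C; NCS (1.2 equiv), −78 → 0 °C; AcOH (1.1 equiv)
Reagents that add atoms: N-chlorosuccinimide (NCS), O=C1CCC(=O)N1Cl
Why: Fluoride cleaves the silyl enol ether to the ammonium enolate, which NCS chlorinates at C2 (electrophilic α-halogenation of a β-keto ester); the chlorine removes the acidic hydrogen, so the keto ester cannot hide as its enolate in the next step, and the configuration of the C–Cl centre is immaterial because it is erased in step 8.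

Step 7
Reactants: 13 methyl (1R,5R)-2-chloro-7-methyl-3-oxo-5-(12-phenyldodecyl)-8-oxabicyclo[3.2.1]oct-6-ene-2-carboxylate
Product: 14 methyl 2-chloro-2-[(2R,5R)-5-(2-methoxy-2-oxoethyl)-3-methyl-5-(12-phenyldodecyl)-2,5-dihydrofuran-2-yl]acetate
Conditions: NaOMe (0.2 equiv), MeOH–THF, −20 → 0 °C; AcOH quench
Reagents that add atoms: methanol, CO
Why: Retro-Claisen (retro-Dieckmann) cleavage: methoxide adds to the strained, non-enolisable ketone and the tetrahedral intermediate expels the α-chloro ester carbanion, which methanol protonates at once, so catalytic base at low temperature should suffice and neither chloride displacement nor E1cB opening of the dihydrofuran (which would scramble C3a) is given time.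

Step 8
Reactants: 14 methyl 2-chloro-2-[(2R,5R)-5-(2-methoxy-2-oxoethyl)-3-methyl-5-(12-phenyldodecyl)-2,5-dihydrofuran-2-yl]acetate
Product: 15 dimethyl 2,2'-[(2S,5R)-3-methyl-5-(12-phenyldodecyl)-2,5-dihydrofuran-2,5-diyl]diacetate
Conditions: Bu3SnH (1.5 equiv), AIBN (cat.), PhMe, 80 °C
Reagents that add atoms: none
Why: Radical chain dehalogenation of an α-chloro ester with tributyltin hydride; the ester-stabilised radical should be reduced by the stannane faster than it can add to the ring alkene, and no ring stereocentre is touched.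

Step 9
Reactants: 15 dimethyl 2,2'-[(2S,5R)-3-methyl-5-(12-phenyldodecyl)-2,5-dihydrofuran-2,5-diyl]diacetate
Product: 16 2,2'-[(2S,5R)-3-methyl-5-(12-phenyldodecyl)-2,5-dihydrofuran-2,5-diyl]diacetic acid
Conditions: LiOH·H2O (5 equiv), THF–MeOH–H2O, 0 °C → rt; then 1 M HCl to pH 3, 0 °C
Reagents that add atoms: lithium hydroxide, [Li+].[OH-]
Why: Saponification of two unhindered methyl esters with LiOH at or below room temperature, conditions under which β-alkoxy esters should not undergo retro-oxa-Michael opening.

Step 10
Reactants: 16 2,2'-[(2S,5R)-3-methyl-5-(12-phenyldodecyl)-2,5-dihydrofuran-2,5-diyl]diacetic acid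
Product: 17 2-[(3aS,5R,6R,6aR)-6-iodo-6a-methyl-2-oxo-5-(12-phenyldodecyl)hexahydrofuro[3,2-b]furan-5-yl]acetic acid
Conditions: I2 (1.5 equiv), NaHCO3 (3 equiv), THF–H2O, 0 °C, dark; Na2S2O3, then pH 3
Reagents that add atoms: iodine, II
Why: Iodolactonisation: the iodonium ion of the C6=C6a alkene is opened at the tertiary carbon C6a in a 5-exo closure by the carboxylate tethered at C3a, which can only reach its own face, so the lactone is cis-fused, C6a takes the configuration of the target and iodine ends up trans on C6; the C5 arm would have to attack the less substituted C6 and should stay as the free acid.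

Step 11
Reactants: 17 2-[(3aS,5R,6R,6aR)-6-iodo-6a-methyl-2-oxo-5-(12-phenyldodecyl)hexahydrofuro[3,2-b]furan-5-yl]acetic acid
Product: 19 plakortone L, (3aS,5S,6aS)-5,6a-dimethyl-5-(12-phenyldodecyl)hexahydrofuro[3,2-b]furan-2-one, via Barton ester 18 (not isolated)
Conditions: N-hydroxypyridine-2-thione, DCC, DMAP (cat.), CH2Cl2, 0 °C → rt, dark; then Bu3SnH (3 equiv), AIBN, PhH, 80 °C
Reagents that add atoms: none
Why: Barton reductive decarboxylation: the O-acyl thiohydroxamate fragments to CO2 and a primary radical that takes hydrogen from Bu3SnH to leave the C5 methyl group, while the same stannyl radical chain reduces the secondary iodide at C6 (standard deiodination of an iodolactone); no stereocentre is involved.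

**Compound list**

1 | phenylmagnesium bromide | Br[Mg]c1ccccc1 | starting material
2 | 1,12-dibromododecane | BrCCCCCCCCCCCCBr | starting material
3 | (12-bromododecyl)benzene | BrCCCCCCCCCCCCc1ccccc1 | intermediate
4 | 3-methylfuran | Cc1ccoc1 | starting material
5 | (4-methylfuran-2-yl)lithium | [Li]c1cc(C)co1 | intermediate
6 | 4-methyl-2-(12-phenyldodecyl)furan | Cc1coc(CCCCCCCCCCCCc2ccccc2)c1 | intermediate
7 | methyl acetoacetate | COC(=O)CC(C)=O | starting material
8 | methyl 2-diazo-3-oxobutanoate | COC(=O)C(=[N+]=[N-])C(C)=O | intermediate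
9 | methyl 3-[(tert-butyldimethylsilyl)oxy]-2-diazobut-3-enoate | COC(=O)C(=[N+]=[N-])C(=C)O[Si](C)(C)C(C)(C)C | intermediate
10 | methyl (1R,5R,6R)-6-{1-[(tert-butyldimethylsilyl)oxy]ethenyl}-5-methyl-3-(12-phenyldodecyl)-2-oxabicyclo[3.1.0]hex-3-ene-6-carboxylate (siloxyvinyl group endo, over the dihydrofuran ring) | COC(=O)[C@@]1(C(=C)O[Si](C)(C)C(C)(C)C)[C@@H]2OC(CCCCCCCCCCCCc3ccccc3)=C[C@]12C | intermediate
11 | methyl (1R,5R)-3-[(tert-butyldimethylsilyl)oxy]-7-methyl-5-(12-phenyldodecyl)-8-oxabicyclo[3.2.1]octa-2,6-diene-2-carboxylate | COC(=O)C1=C(O[Si](C)(C)C(C)(C)C)C[C@]2(CCCCCCCCCCCCc3ccccc3)C=C(C)[C@H]1O2 | intermediate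
12 | tetrabutylammonium enolate of methyl (1R,5R)-7-methyl-3-oxo-5-(12-phenyldodecyl)-8-oxabicyclo[3.2.1]oct-6-ene-2-carboxylate | COC(=O)C1=C([O-])C[C@]2(CCCCCCCCCCCCc3ccccc3)C=C(C)[C@H]1O2.CCCC[N+](CCCC)(CCCC)CCCC | intermediate
13 | methyl (1R,5R)-2-chloro-7-methyl-3-oxo-5-(12-phenyldodecyl)-8-oxabicyclo[3.2.1]oct-6-ene-2-carboxylate (C2 configuration not controlled) | COC(=O)C1(Cl)C(=O)C[C@]2(CCCCCCCCCCCCc3ccccc3)C=C(C)[C@H]1O2 | intermediate
14 | methyl 2-chloro-2-[(2R,5R)-5-(2-methoxy-2-oxoethyl)-3-methyl-5-(12-phenyldodecyl)-2,5-dihydrofuran-2-yl]acetate (both C–Cl epimers) | COC(=O)C(Cl)[C@@H]1O[C@@](CC(=O)OC)(CCCCCCCCCCCCc2ccccc2)C=C1C | intermediate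
15 | dimethyl 2,2'-[(2S,5R)-3-methyl-5-(12-phenyldodecyl)-2,5-dihydrofuran-2,5-diyl]diacetate | COC(=O)C[C@@H]1O[C@@](CC(=O)OC)(CCCCCCCCCCCCc2ccccc2)C=C1C | intermediate
16 | 2,2'-[(2S,5R)-3-methyl-5-(12-phenyldodecyl)-2,5-dihydrofuran-2,5-diyl]diacetic acid | OC(=O)C[C@@H]1O[C@@](CC(=O)O)(CCCCCCCCCCCCc2ccccc2)C=C1C | intermediate
17 | 2-[(3aS,5R,6R,6aR)-6-iodo-6a-methyl-2-oxo-5-(12-phenyldodecyl)hexahydrofuro[3,2-b]furan-5-yl]acetic acid | OC(=O)C[C@]1(CCCCCCCCCCCCc2ccccc2)[C@@H](I)[C@]2(C)OC(=O)C[C@@H]2O1 | intermediate
18 | 2-thioxopyridin-1(2H)-yl 2-[(3aS,5R,6R,6aR)-6-iodo-6a-methyl-2-oxo-5-(12-phenyldodecyl)hexahydrofuro[3,2-b]furan-5-yl]acetate | S=C1C=CC=CN1OC(=O)C[C@]2(CCCCCCCCCCCCc3ccccc3)[C@@H](I)[C@]4(C)OC(=O)C[C@@H]4O2 | intermediate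
19 | plakortone L, (3aS,5S,6aS)-5,6a-dimethyl-5-(12-phenyldodecyl)hexahydrofuro[3,2-b]furan-2-one | C[C@]1(CCCCCCCCCCCCc2ccccc2)C[C@]2(C)OC(=O)C[C@@H]2O1 | target

**Count**

Total step count: 11. Longest linear sequence: 9 steps (1, 2, 5, 6, 7, 8, 9, 10, 11).

**Steps most likely to fail**

Step 5. The carbene transfer may discriminate poorly between the two faces of this 2,4-dialkylfuran, or the dipolar intermediate may open the furan to a trienone instead of closing the cyclopropane. The fallback moves the source of asymmetry from the catalyst to an ester auxiliary. It sets out from 6 and commercial methyl lactate and comes back at 14.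
- The enantiomer of methyl lactate that gives the (1R,5R)-oxabicycle is acetoacetylated with 2,2,6-trimethyl-4H-1,3-dioxin-4-one (xylene, 130 °C) to 1-methoxy-1-oxopropan-2-yl 3-oxobutanoate F1.
- Diazo transfer (p-ABSA, Et3N) gives the diazo keto ester F2, and silylation (TBSOTf, Et3N) gives the siloxyvinyl diazo ester F3.
- Decomposition of F3 with achiral dirhodium tetraoctanoate, Rh2(O2CC7H15)4, in the presence of 6 (hexanes, reflux) should give the lactate-bearing oxabicycle F4, the auxiliary carbonyl steering the furan to one carbene face.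
- Desilylative chlorination as in step 6 gives the chloro keto ester F5.
- NaOMe in MeOH then effects retro-Claisen cleavage and methanolysis of the lactate ester in one pot, which returns 14.

Step 2. Metalation may take place in part at C2, next to the methyl group, and the isomeric 2-alkyl-3-methylfuran would travel with 6 through chromatography. The fallback builds the furan ring so that connectivity fixes the substitution pattern. It sets out from 3 and comes back at 6.
- 2-Methylbut-1-en-3-yne is deprotonated (n-BuLi, THF, −78 °C) and alkylated with 3 (DMPU, rt) to 2-methyl-16-phenylhexadec-1-en-3-yne F6.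
- Dihydroxylation of the 1,1-disubstituted alkene (OsO4 cat., NMO, acetone–water) gives 2-methyl-16-phenylhexadec-3-yne-1,2-diol F7. It is racemic, and its stereocentre disappears on aromatisation.
- AgNO3 on silica gel (CH2Cl2, rt) brings about 5-endo-dig cyclisation of the primary hydroxyl onto the alkyne and dehydration to 6.

Step 10. The iodonium ion may be captured by the carboxylate of the C5 arm at C6, or by both arms without preference, so that the two acids are not told apart. The fallback replaces kinetic halonium capture by reversible Markovnikov protonation. It sets out from 16 and comes back at 19.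
- A catalytic strong acid (TfOH, CH2Cl2, 0 °C, or Amberlyst 15) protonates C6; the tertiary C6a cation can be trapped as a cis-fused five-membered lactone only by the C3a arm.
- This should give 2-[(3aS,5S,6aS)-6a-methyl-2-oxo-5-(12-phenyldodecyl)hexahydrofuro[3,2-b]furan-5-yl]acetic acid F8.
- Conversion into its 2-thioxopyridin-1(2H)-yl ester F9 (N-hydroxypyridine-2-thione, DCC) and photolysis with t-BuSH then give 19 directly, with no iodide to remove.

**Further compounds**

F1 | step 5 | 1-methoxy-1-oxopropan-2-yl 3-oxobutanoate (one enantiomer; lactate stereocentre left unspecified in the SMILES of F1–F5) | CC(=O)CC(=O)OC(C)C(=O)OC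
F2 | step 5 | 1-methoxy-1-oxopropan-2-yl 2-diazo-3-oxobutanoate | CC(=O)C(=[N+]=[N-])C(=O)OC(C)C(=O)OC
F3 | step 5 | 1-methoxy-1-oxopropan-2-yl 3-[(tert-butyldimethylsilyl)oxy]-2-diazobut-3-enoate | C=C(O[Si](C)(C)C(C)(C)C)C(=[N+]=[N-])C(=O)OC(C)C(=O)OC
F4 | step 5 | 1-methoxy-1-oxopropan-2-yl (1R,5R)-3-[(tert-butyldimethylsilyl)oxy]-7-methyl-5-(12-phenyldodecyl)-8-oxabicyclo[3.2.1]octa-2,6-diene-2-carboxylate | COC(=O)C(C)OC(=O)C1=C(O[Si](C)(C)C(C)(C)C)C[C@]2(CCCCCCCCCCCCc3ccccc3)C=C(C)[C@H]1O2
F5 | step 5 | 1-methoxy-1-oxopropan-2-yl (1R,5R)-2-chloro-7-methyl-3-oxo-5-(12-phenyldodecyl)-8-oxabicyclo[3.2.1]oct-6-ene-2-carboxylate | COC(=O)C(C)OC(=O)C1(Cl)C(=O)C[C@]2(CCCCCCCCCCCCc3ccccc3)C=C(C)[C@H]1O2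
F6 | step 2 | 2-methyl-16-phenylhexadec-1-en-3-yne | C=C(C)C#CCCCCCCCCCCCCc1ccccc1
F7 | step 2 | 2-methyl-16-phenylhexadec-3-yne-1,2-diol (racemic) | OCC(C)(O)C#CCCCCCCCCCCCCc1ccccc1
F8 | step 10 | 2-[(3aS,5S,6aS)-6a-methyl-2-oxo-5-(12-phenyldodecyl)hexahydrofuro[3,2-b]furan-5-yl]acetic acid | OC(=O)C[C@]1(CCCCCCCCCCCCc2ccccc2)C[C@]2(C)OC(=O)C[C@@H]2O1
F9 | step 10 | 2-thioxopyridin-1(2H)-yl 2-[(3aS,5S,6aS)-6a-methyl-2-oxo-5-(12-phenyldodecyl)hexahydrofuro[3,2-b]furan-5-yl]acetate | S=C1C=CC=CN1OC(=O)C[C@]2(CCCCCCCCCCCCc3ccccc3)C[C@]4(C)OC(=O)C[C@@H]4O2
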